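**Retrosynthetic overview**

1. The strategy rests on ring B (C5–C10): its quaternary C9 lies 1,4 to the C6 carbonyl and, with C11 read as a formyl group, C9 is the α-carbon of an enal. Ring B is therefore the retron of a [4+2] addition of a ring A 2-silyloxydiene (C10=C5–C6(OSi)=C7) to tiglaldehyde (C8=C9–C11HO), forming C7–C8 and C9–C10.
2. Ring A comes first, from 2-methylcyclohexane-1,3-dione: hydroxymethylation, a desymmetrising Corey–Bakshi–Shibata reduction that fixes C4, a C3/C19 acetonide, then C5 enol triflate, Stille coupling and silyl enol ether formation.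
3. Ring B is closed second by the catalytic asymmetric Diels–Alder reaction, which sets C9.
4. The side chain C12–C16 follows from the C11 aldehyde by Wittig methylenation and hydroboration/B-alkyl Suzuki coupling with an (E)-3-iodobut-2-enyl silyl ether, which fixes the E alkene.
5. The C5=C6 silyl enol ether is dehydrogenated to the C5=C10 enone, C7 is hydroxylated, and after acetonide removal and C19 acetylation a double oxidation gives the C3 ketone and the C6/C7 diosphenol; C15 is unmasked last.

Key step: step 8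

**Remarks on the chemistry**

- Locants: ring A = C1, C2, C3, C4, C5, C10; ring B = C5–C10; chain C11–C15 on C9; C16 = methyl on C13; C19 = oxygenated carbon on C4. Descriptors in the names of 16–30 use these locants.
- Assumption: the sense of induction in step 8 is taken from the accepted pre-transition-state model of the enal–oxazaborolidinium complex. On that model the (S)-catalyst leaves the Re face of C9 open, so the (R)-catalyst is chosen; the catalyst choice in step 3 rests likewise on the standard model with the quaternary carbon as the large group.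
- Compounds 16–23 are drawn with the C10 configuration of the endo-formyl mode, and 26–28 with C7–OH trans to the C8 methyl. Epimers at C10 and C7 converge, because C7, C8 and C10 all become trigonal.

**Route**

Step 1
Reactants: 1 2-methylcyclohexane-1,3-dione; 2 formaldehyde
Product: 3 2-(hydroxymethyl)-2-methylcyclohexane-1,3-dione
Conditions: 37% aq. HCHO, H2O, rt
Reagents that add atoms: none
Why: Aldol hydroxymethylation at the doubly activated C2 of the enolised dione, which carries a single hydrogen and so stops at the mono-adduct.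

Step 2
Reactants: 3 2-(hydroxymethyl)-2-methylcyclohexane-1,3-dione
Product: 4 silyl ether dione
Conditions: TBSCl, imidazole, CH2Cl2, 0 °C to rt
Reagents that add atoms: tert-butyldimethylsilyl chloride, CC(C)(C)[Si](C)(C)Cl
Why: Silylation of the primary alcohol under weakly basic conditions blocks retro-aldol loss of formaldehyde and gives the bulky C4 substituent needed for the next step.

Step 3
Reactants: 4 silyl ether dione
Product: 5 (2S,3S)-hydroxy ketone
Conditions: (R)-2-methyl-CBS-oxazaborolidine (20 mol%), catecholborane (1.1 equiv), toluene, −78 °C; aqueous work-up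
Reagents that add atoms: none
Why: Corey–Bakshi–Shibata reduction used as a desymmetrisation, in which the catalyst–borane complex should reduce one enantiotopic carbonyl to the (S)-carbinol on the face anti to the bulkier silyloxymethyl group, so that C3 is set and C4 is thereby fixed as S; the minor trans diastereomer has the opposite C4 configuration and is removed by chromatography.

Step 4
Reactants: 5 (2S,3S)-hydroxy ketone
Product: 7 acetonide ketone, via keto diol 6 (not isolated)
Conditions: HCl (cat.), MeOH, 0 °C to rt; evaporate; Me2C(OMe)2, PPTS, acetone, rt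
Reagents that add atoms: 2,2-dimethoxypropane, COC(C)(C)OC
Why: Acidic methanolysis of the primary silyl ether followed by acetal exchange gives the cis-fused 1,3-dioxane of the syn 1,3-diol; the acidic medium avoids retro-aldol scrambling of the quaternary C4.

Step 5
Reactants: 7 acetonide ketone
Product: 9 enol triflate, via potassium enolate 8 (not isolated)
Conditions: KN(SiMe3)2, THF, −78 °C; PhNTf2, −78 to 0 °C; aq. NH4Cl
Reagents that add atoms: N-phenylbis(trifluoromethanesulfonimide), O=S(=O)(N(c1ccccc1)S(=O)(=O)C(F)(F)F)C(F)(F)F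
Why: Enolate O-triflation, regiochemically unambiguous because C4 is quaternary and only C10 carries α-hydrogens, gives the C5=C10 enol triflate.

Step 6
Reactants: 9 enol triflate; 10 tributyl(1-ethoxyvinyl)stannane
Product: 12 methyl enone, via ethoxydiene 11 (not isolated)
Conditions: Pd(PPh3)4 (5 mol%), LiCl, THF, 65 °C; then 1 M aq. HCl, THF, 0 °C
Reagents that add atoms: water, O
Why: Stille coupling of the vinyl triflate with an acyl-anion equivalent on zerovalent palladium, then fast hydrolysis of the enol ether at a rate the acetonide should survive, installs C6 and C7 as an acetyl group.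

Step 7
Reactants: 12 methyl enone
Product: 14 ring A silyloxydiene, via potassium dienolate 13 (not isolated)
Conditions: KN(SiMe3)2, THF, −78 °C; i-Pr3SiOTf, −78 to 0 °C; Et3N-deactivated SiO2
Reagents that add atoms: triisopropylsilyl trifluoromethanesulfonate, CC(C)[Si](C(C)C)(C(C)C)OS(=O)(=O)C(F)(F)F
Why: Kinetic α′-deprotonation of the enone at the acetyl methyl and O-silylation give the cross-conjugated 2-silyloxydiene C10=C5–C6(OSi)=C7.

Step 8
Reactants: 14 ring A silyloxydiene; 15 tiglaldehyde
Product: 16 Diels–Alder adduct (C9 aldehyde; C5=C6 silyl enol ether)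
Conditions: (R)-B-(o-tolyl)oxazaborolidine of α,α-diphenylprolinol (20 mol%), Tf2NH (17 mol%), 15 (3 equiv), CH2Cl2, −78 to −40 °C; Et3N quench
Reagents that add atoms: none
Why: The protonated oxazaborolidine binds the formyl oxygen of s-trans tiglaldehyde (with a formyl C–H···O contact to the ring oxygen) and lowers its LUMO, and a concerted, asynchronous Diels–Alder reaction follows in which the enol terminus C7 bonds to the β-carbon C8 ahead of C10 to the α-carbon C9. The closest known reaction type is the oxazaborolidinium-catalysed enantioselective Diels–Alder reaction of α-substituted enals with 2-silyloxy-1,3-dienes. Ring B closes by suprafacial [4+2] addition on both partners, which places the C8 and C9 methyl groups cis. C9 is created on the dienophile and is set by the catalyst alone: a phenyl group of the (R)-catalyst covers the Re face of C9 (CHO > C8 > CH3), so C10 adds to the Si face; C8 follows from the E geometry and C10 from the endo/exo mode, and both are later made trigonal. The step needs para regiochemistry (C6–OSi 1,4 to C9), secured by the large HOMO coefficient at C7 of the 2-silyloxydiene, and enantioface selection on the enal, which is independent of the remote C4 centre; a small deficit of Tf2NH relative to the oxazaborolidine keeps free acid from cleaving the acetonide or the diene.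

Step 9
Reactants: 16 Diels–Alder adduct
Product: 17 C9 vinyl compound
Conditions: Ph3PCH3Br, KOt-Bu, THF, 0 °C to rt
Reagents that add atoms: methyltriphenylphosphonium bromide, C[P+](c1ccccc1)(c1ccccc1)c1ccccc1.[Br-]
Why: Wittig methylenation of the non-enolisable neopentyl aldehyde adds C12; the silyl enol ether and acetonide are inert to the ylide.

Step 10
Reactants: 18 but-2-yn-1-ol
Product: 19 silyl ether of but-2-yn-1-ol
Conditions: TBDPSCl, imidazole, CH2Cl2, rt
Reagents that add atoms: tert-butyldiphenylsilyl chloride, CC(C)(C)[Si](Cl)(c1ccccc1)c1ccccc1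
Why: Standard silylation gives an acid-stable protecting group for C15–OH that can be removed at the end with fluoride without touching an acetate.

Step 11
Reactants: 19 silyl ether of but-2-yn-1-ol
Product: 21 (E)-vinyl iodide, via alkenylzirconocene 20 (not isolated)
Conditions: Cp2Zr(H)Cl (2 equiv), THF, 50 °C; then I2, 0 °C
Reagents that add atoms: iodine, II
Why: Syn hydrozirconation of the internal alkyne, equilibrated with excess reagent to place zirconium on the methyl-bearing carbon remote from the silyloxymethyl group, and iodinolysis with retention give the E iodide that defines the C13=C14 geometry.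

Step 12
Reactants: 17 C9 vinyl compound; 21 (E)-vinyl iodide
Product: 23 side-chain coupled silyl enol ether, via B-alkyl-9-BBN 22 (not isolated)
Conditions: 9-BBN, THF, rt; then 21, Pd(dppf)Cl2 (5 mol%), AsPh3, Cs2CO3, DMF/H2O, rt
Reagents that add atoms: none
Why: Anti-Markovnikov hydroboration of the terminal alkene (the tetrasubstituted enol ether is inert) and B-alkyl Suzuki–Miyaura coupling form C12–C13 with retention of the E geometry.

Step 13
Reactants: 23 side-chain coupled silyl enol ether
Product: 24 C5=C10 enone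
Conditions: Pd(OAc)2 (1.2 equiv), MeCN, 40 °C
Reagents that add atoms: none
Why: Saegusa–Ito oxidation, in which the silyl enol ether gives a divalent palladium enolate at C5 and β-hydride elimination can only take the C10 hydrogen because C4 is quaternary; this removes the C10 stereocentre.

Step 14
Reactants: 24 C5=C10 enone
Product: 26 C7 acyloin, via potassium enolate 25 (not isolated)
Conditions: KN(SiMe3)2, THF, −78 °C; 3-phenyl-2-(phenylsulfonyl)oxaziridine, −78 °C; aq. NH4Cl
Reagents that add atoms: 3-phenyl-2-(phenylsulfonyl)oxaziridine, O=S(=O)(N1OC1c1ccccc1)c1ccccc1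
Why: Kinetic α′-deprotonation at C7 and Davis enolate hydroxylation introduce the C7 oxygen without an electrophilic oxidant that would attack the side-chain alkene; the C7 configuration is irrelevant.

Step 15
Reactants: 26 C7 acyloin
Product: 27 triol
Conditions: AcOH/THF/H2O (3:1:1), 40 °C
Reagents that add atoms: none
Why: Mild acid hydrolysis of the acetonide, which the primary tert-butyldiphenylsilyl ether and the acyloin should tolerate.

Step 16
Reactants: 27 triol
Product: 28 C19 monoacetate
Conditions: AcCl (1.05 equiv), 2,4,6-collidine, CH2Cl2, −78 to −40 °C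
Reagents that add atoms: acetyl chloride, CC(Cl)=O
Why: Low-temperature acylation with acetyl chloride and a hindered pyridine base is selective for primary alcohols, and here the competitors are a secondary C3–OH beside a quaternary carbon and a hydrogen-bonded secondary acyloin OH.

Step 17
Reactants: 28 C19 monoacetate
Product: 30 C15-silylated target, via 6,7-dione 29 (not isolated)
Conditions: Dess–Martin periodinane (2.5 equiv), CH2Cl2, 0 °C to rt
Reagents that add atoms: none
Why: Dess–Martin oxidation of both secondary carbinols gives the C3 ketone and the C6,C7-dione, which enolises toward C8 (its only α-hydrogen) to the diosphenol and so removes the C7 and C8 stereocentres.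

Step 18
Reactants: 30 C15-silylated target
Product: 31 CNP0512382.1
Conditions: HF·pyridine, THF/pyridine, 0 °C to rt
Reagents that add atoms: none
Why: Buffered fluoride cleavage of the silyl ether under non-basic conditions leaves the acetate and the retro-aldol-prone β-acetoxy ketone intact.

**Compound list**

1 | 2-methylcyclohexane-1,3-dione | CC1C(=O)CCCC1=O | starting material
2 | formaldehyde (37% aqueous) | C=O | starting material
3 | 2-(hydroxymethyl)-2-methylcyclohexane-1,3-dione | CC1(CO)C(=O)CCCC1=O | intermediate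
4 | 2-{[(tert-butyldimethylsilyl)oxy]methyl}-2-methylcyclohexane-1,3-dione | CC1(CO[Si](C)(C)C(C)(C)C)C(=O)CCCC1=O | intermediate
5 | (2S,3S)-2-{[(tert-butyldimethylsilyl)oxy]methyl}-3-hydroxy-2-methylcyclohexan-1-one (OH cis to CH2OSi) | CC(C)(C)[Si](C)(C)OC[C@@]1(C)[C@@H](O)CCCC1=O | intermediate
6 | (2S,3S)-3-hydroxy-2-(hydroxymethyl)-2-methylcyclohexan-1-one | OC[C@@]1(C)[C@@H](O)CCCC1=O | intermediate
7 | (4aS,8aS)-2,2,4a-trimethylhexahydro-4H-1,3-benzodioxin-5-one (cis-fused 3,19-acetonide ketone) | CC1(C)OC[C@@]2(C)[C@@H](O1)CCCC2=O | intermediate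
8 | potassium enolate of 7 (C5–O, C5=C10) | CC1(C)OC[C@@]2(C)[C@@H](O1)CCC=C2[O-].[K+] | intermediate
9 | (4aS,8aS)-2,2,4a-trimethyl-4a,7,8,8a-tetrahydro-4H-1,3-benzodioxin-5-yl trifluoromethanesulfonate | CC1(C)OC[C@@]2(C)[C@@H](O1)CCC=C2OS(=O)(=O)C(F)(F)F | intermediate
10 | tributyl(1-ethoxyvinyl)stannane | CCCC[Sn](CCCC)(CCCC)C(=C)OCC | starting material
11 | (4aS,8aS)-5-(1-ethoxyvinyl)-2,2,4a-trimethyl-4a,7,8,8a-tetrahydro-4H-1,3-benzodioxine | CC1(C)OC[C@@]2(C)[C@@H](O1)CCC=C2C(=C)OCC | intermediate
12 | 1-[(4aS,8aS)-2,2,4a-trimethyl-4a,7,8,8a-tetrahydro-4H-1,3-benzodioxin-5-yl]ethan-1-one | CC1(C)OC[C@@]2(C)[C@@H](O1)CCC=C2C(C)=O | intermediate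
13 | potassium dienolate of 12 (C6–O, C6=C7) | CC1(C)OC[C@@]2(C)[C@@H](O1)CCC=C2C(=C)[O-].[K+] | intermediate
14 | triisopropyl({1-[(4aS,8aS)-2,2,4a-trimethyl-4a,7,8,8a-tetrahydro-4H-1,3-benzodioxin-5-yl]vinyl}oxy)silane (ring A 2-silyloxydiene) | CC1(C)OC[C@@]2(C)[C@@H](O1)CCC=C2C(=C)O[Si](C(C)C)(C(C)C)C(C)C | intermediate
15 | tiglaldehyde, (E)-2-methylbut-2-enal | C/C=C(\C)C=O | starting material
16 | (3S,4S,8S,9R,10S)-Diels–Alder adduct: 3,19-acetonide, C5=C6 enol ether with OSi(i-Pr)3 on C6, C8 and C9 methyls cis, CHO on C9 | CC1(C)OC[C@@]2(C)[C@@H](O1)CC[C@H]3C2=C(O[Si](C(C)C)(C(C)C)C(C)C)C[C@H](C)[C@@]3(C)C=O | intermediate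
17 | (3S,4S,8S,9R,10R)-C9 vinyl compound (C11=C12 in place of the formyl group of 16) | CC1(C)OC[C@@]2(C)[C@@H](O1)CC[C@H]3C2=C(O[Si](C(C)C)(C(C)C)C(C)C)C[C@H](C)[C@@]3(C)C=C | intermediate
18 | but-2-yn-1-ol | CC#CCO | starting material
19 | tert-butyl(but-2-yn-1-yloxy)diphenylsilane | CC#CCO[Si](c1ccccc1)(c1ccccc1)C(C)(C)C | intermediate
20 | (E)-alkenylzirconocene chloride (Zr on C3 of the butenyl ether, trans to CH2OSi) | C/C(=C\CO[Si](c1ccccc1)(c1ccccc1)C(C)(C)C)[Zr](Cl)(C1C=CC=C1)C1C=CC=C1 | intermediate
21 | (E)-tert-butyl[(3-iodobut-2-en-1-yl)oxy]diphenylsilane | C/C(I)=C\CO[Si](c1ccccc1)(c1ccccc1)C(C)(C)C | intermediate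
22 | B-alkyl-9-borabicyclo[3.3.1]nonane from 17 (boron on C12) | CC1(C)OC[C@@]2(C)[C@@H](O1)CC[C@H]3C2=C(O[Si](C(C)C)(C(C)C)C(C)C)C[C@H](C)[C@@]3(C)CCB4C5CCCC4CCC5 | intermediate
23 | (3S,4S,8S,9R,10R,13E)-silyl enol ether with full side chain, C15–OSi(t-Bu)Ph2 | CC1(C)OC[C@@]2(C)[C@@H](O1)CC[C@H]3C2=C(O[Si](C(C)C)(C(C)C)C(C)C)C[C@H](C)[C@@]3(C)CC/C(C)=C/CO[Si](c4ccccc4)(c4ccccc4)C(C)(C)C | intermediate
24 | (3S,4S,8S,9R,13E)-5(10)-en-6-one, 3,19-acetonide, C15–OSi(t-Bu)Ph2 | CC1(C)OC[C@@]2(C)[C@@H](O1)CCC3=C2C(=O)C[C@H](C)[C@@]3(C)CC/C(C)=C/CO[Si](c4ccccc4)(c4ccccc4)C(C)(C)C | intermediate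
25 | potassium C6(O)=C7 enolate of 24 | CC1(C)OC[C@@]2(C)[C@@H](O1)CCC3=C2C([O-])=C[C@H](C)[C@@]3(C)CC/C(C)=C/CO[Si](c4ccccc4)(c4ccccc4)C(C)(C)C.[K+] | intermediate
26 | (3S,4S,7S,8R,9R,13E)-7-hydroxy-5(10)-en-6-one, 3,19-acetonide, C15–OSi(t-Bu)Ph2 | CC1(C)OC[C@@]2(C)[C@@H](O1)CCC3=C2C(=O)[C@@H](O)[C@H](C)[C@@]3(C)CC/C(C)=C/CO[Si](c4ccccc4)(c4ccccc4)C(C)(C)C | intermediate
27 | (3S,4S,7S,8R,9R,13E)-3,7,19-triol of the 5(10)-en-6-one, C15–OSi(t-Bu)Ph2 | OC[C@@]1(C)[C@@H](O)CCC2=C1C(=O)[C@@H](O)[C@H](C)[C@@]2(C)CC/C(C)=C/CO[Si](c3ccccc3)(c3ccccc3)C(C)(C)C | intermediate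
28 | (3S,4S,7S,8R,9R,13E)-19-acetoxy-3,7-diol of the 5(10)-en-6-one, C15–OSi(t-Bu)Ph2 | CC(=O)OC[C@@]1(C)[C@@H](O)CCC2=C1C(=O)[C@@H](O)[C@H](C)[C@@]2(C)CC/C(C)=C/CO[Si](c3ccccc3)(c3ccccc3)C(C)(C)C | intermediate
29 | (4S,8R,9R,13E)-19-acetoxy-5(10)-ene-3,6,7-trione, C15–OSi(t-Bu)Ph2 | CC(=O)OC[C@@]1(C)C(=O)CCC2=C1C(=O)C(=O)[C@H](C)[C@@]2(C)CC/C(C)=C/CO[Si](c3ccccc3)(c3ccccc3)C(C)(C)C | intermediate
30 | (4S,9S,13E)-19-acetoxy-7-hydroxy-5(10),7-diene-3,6-dione, C15–OSi(t-Bu)Ph2 | CC(=O)OC[C@@]1(C)C(=O)CCC2=C1C(=O)C(O)=C(C)[C@@]2(C)CC/C(C)=C/CO[Si](c3ccccc3)(c3ccccc3)C(C)(C)C | intermediate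
31 | CNP0512382.1, (4S,9S,13E)-19-acetoxy-7,15-dihydroxy-5(10),7,13-triene-3,6-dione | CC(=O)OC[C@@]1(C)C(=O)CCC2=C1C(=O)C(O)=C(C)[C@@]2(C)CC/C(C)=C/CO | target

**Step count**

Total steps: 18. Longest linear sequence: 16 (steps 1–9 and 12–18); steps 10 and 11 form the side-chain branch.

**Steps most likely to fail**

Step 8. The diene may not reach the s-cis geometry next to the quaternary C4 in front of the bulky catalyst-bound enal, so that cycloaddition is outrun by Mukaiyama-type addition to the formyl group or by protodesilylation, or the enal faces may be poorly discriminated. The fallback sets out from 14 (with 15) and makes the same two bonds under substrate control with a small achiral Lewis acid (Me2AlCl, CH2Cl2, −78 to −30 °C), a standard promoter for Diels–Alder additions of silyloxydienes to hindered enals. The C4 centre then makes the two C9 series diastereomers, so 16 (with its C10 epimer) is separated by chromatography from the ring B antipodal adduct F1, and the route is rejoined at 16.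

Step 13. Transfer of the hindered, tetrasubstituted triisopropylsilyl enol ether to palladium and β-hydride elimination from the neopentyl-type C5 may be slow, leaving room for allylic oxidation of the side chain or simple hydrolysis to the saturated ketone. The fallback sets out from 23 and keeps the regiochemical information of the enol ether: bromination with NBS (THF, −78 to 0 °C) at C5 should give the C5-bromo ketone F2, and dehydrobromination (Li2CO3, LiBr, DMF, 110 °C), possible only toward C10, returns to the route at 24.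

Step 16. Acetylation may not stop at the neopentyl C19 hydroxyl and may spread to the C7 acyloin hydroxyl. The fallback sets out from 26 and removes the competition by protecting C7 first, finishing with an acyloin-selective oxidation. Silylation (TBSOTf, 2,6-lutidine, CH2Cl2, −78 °C) gives the C7 silyl ether F3; acetonide hydrolysis (AcOH/THF/H2O) gives the 3,19-diol F4; acetylation (Ac2O, pyridine, 0 °C), now only against the hindered C3–OH, gives the C19 acetate F5; Dess–Martin oxidation gives the C3 ketone F6; HF·pyridine removes both silyl groups to give the acyloin allylic alcohol F7; and Cu(OAc)2 in MeOH, which oxidises α-hydroxy ketones but not allylic alcohols, gives the diosphenol and so comes back at the target 31.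

**Further compounds**

F1 | step 8 | (3S,4S,8R,9S,10R)-diastereomer of 16 (ring B centres antipodal) | CC1(C)OC[C@@]2(C)[C@@H](O1)CC[C@@H]3C2=C(O[Si](C(C)C)(C(C)C)C(C)C)C[C@@H](C)[C@]3(C)C=O
F2 | step 13 | C5-bromo-6-ketone from 23 (C5 epimers; 3S,4S,8S,9R,10R) | CC1(C)OC[C@@]2(C)[C@@H](O1)CC[C@H]3C2(Br)C(=O)C[C@H](C)[C@@]3(C)CC/C(C)=C/CO[Si](c4ccccc4)(c4ccccc4)C(C)(C)C
F3 | step 16 | C7 tert-butyldimethylsilyl ether of 26 | CC1(C)OC[C@@]2(C)[C@@H](O1)CCC3=C2C(=O)[C@@H](O[Si](C)(C)C(C)(C)C)[C@H](C)[C@@]3(C)CC/C(C)=C/CO[Si](c4ccccc4)(c4ccccc4)C(C)(C)C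
F4 | step 16 | 3,19-diol with C7–OSi(t-Bu)Me2 and C15–OSi(t-Bu)Ph2 | OC[C@@]1(C)[C@@H](O)CCC2=C1C(=O)[C@@H](O[Si](C)(C)C(C)(C)C)[C@H](C)[C@@]2(C)CC/C(C)=C/CO[Si](c3ccccc3)(c3ccccc3)C(C)(C)C
F5 | step 16 | C19 acetate of F4 | CC(=O)OC[C@@]1(C)[C@@H](O)CCC2=C1C(=O)[C@@H](O[Si](C)(C)C(C)(C)C)[C@H](C)[C@@]2(C)CC/C(C)=C/CO[Si](c3ccccc3)(c3ccccc3)C(C)(C)C
F6 | step 16 | C3 ketone of F5 | CC(=O)OC[C@@]1(C)C(=O)CCC2=C1C(=O)[C@@H](O[Si](C)(C)C(C)(C)C)[C@H](C)[C@@]2(C)CC/C(C)=C/CO[Si](c3ccccc3)(c3ccccc3)C(C)(C)C
F7 | step 16 | 19-acetoxy-7,15-dihydroxy-5(10),13-diene-3,6-dione (C7 acyloin) | CC(=O)OC[C@@]1(C)C(=O)CCC2=C1C(=O)[C@@H](O)[C@H](C)[C@@]2(C)CC/C(C)=C/CO
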